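**Retrosynthetic overview**

- The strategy rests on ring A of the flavone: it is hexasubstituted, C5–OH and C8–OMe are para, and the four contiguous oxygen-bearing carbons C5, C6, C7 and C8 together form the C4O4 unit of a squarate.
- Ring A is opened at C8–C8a to a 4-hydroxy-4-(4-pyranon-3-yl)cyclobutenone; C4a–C5 comes from addition of a 3-magnesiated pyranone to a squarate carbonyl.
- C6–OMe and C7–OBn are told apart on a squarate mono-ketal: benzyloxy is exchanged into the β-position, and the pyranonyl metal then adds to the single free carbonyl, which lies next to the methoxy carbon.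
- Ring C (the γ-pyranone) is built from the ring B acid chloride and 3-iodo-4-methoxybutenone, so the iodine arrives at pyranone C3 without a selectivity question; ring B comes from methoxyhydroquinone.
- Ring order: B (given), then C, then A; the route ends with methylation of the 8-OH and hydrogenolysis of three benzyl ethers.

Key step: step 11

Remark: the hydroquinone-type compounds 1, 20 and 22 are air-sensitive and are handled under argon. Compounds 16 and 17 are racemic; their carbinol centre becomes the aromatic C5 in step 11, so its configuration is without consequence.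

**Route**

Step 1
Reactants: 1 methoxyhydroquinone
Product: 2 1,4-bis(benzyloxy)-2-methoxybenzene
Conditions: BnBr, K2CO3, DMF, 60 °C, N2
Reagents that add atoms: benzyl bromide BrCc1ccccc1
Why: Williamson ether synthesis on both phenols, which masks ring B as a bis(benzyl ether) that survives every later step and is removed by the final hydrogenolysis.

Step 2
Reactants: 2 1,4-bis(benzyloxy)-2-methoxybenzene
Product: 4 2,5-bis(benzyloxy)-4-methoxybenzaldehyde, via iminium chloride 3 (not isolated)
Conditions: POCl3, DMF, 0 → 60 °C; then ice/H2O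
Reagents that add atoms: N,N-dimethylformamide CN(C)C=O; water O
Why: Vilsmeier–Haack formylation of a 1,2,4-trialkoxybenzene should go to the one position that is para to the methoxy group and ortho to a benzyloxy group, which is the ring B attachment carbon.

Step 3
Reactants: 4 2,5-bis(benzyloxy)-4-methoxybenzaldehyde
Product: 5 2,5-bis(benzyloxy)-4-methoxybenzoic acid
Conditions: NaClO2, NaH2PO4, 2-methyl-2-butene, t-BuOH/THF/H2O, rt
Reagents that add atoms: sodium chlorite [Na+].[O-]Cl=O
Why: Pinnick oxidation converts the aldehyde to the acid, and the alkene scavenger keeps hypochlorite away from the electron-rich ring.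

Step 4
Reactants: 5 2,5-bis(benzyloxy)-4-methoxybenzoic acid
Product: 6 2,5-bis(benzyloxy)-4-methoxybenzoyl chloride
Conditions: (COCl)2, DMF (cat.), CH2Cl2, 0 °C → rt; used crude
Reagents that add atoms: oxalyl chloride ClC(=O)C(=O)Cl
Why: Standard acid chloride formation through the catalytic chloroiminium species, under conditions that leave aryl benzyl ethers untouched.

Step 5
Reactants: 7 (E)-4-methoxybut-3-en-2-one
Product: 8 (Z)-3-iodo-4-methoxybut-3-en-2-one
Conditions: I2, pyridine, CH2Cl2, 0 °C → rt
Reagents that add atoms: iodine II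
Why: Electrophilic α-iodination of a push-pull β-alkoxy enone, in which iodine attacks the nucleophilic α-carbon and pyridine removes the proton from the resulting oxocarbenium ion, so the halogen is fixed on the carbon that becomes pyranone C3.

Step 6
Reactants: 8 (Z)-3-iodo-4-methoxybut-3-en-2-one; 6 2,5-bis(benzyloxy)-4-methoxybenzoyl chloride
Product: 11 6-[2,5-bis(benzyloxy)-4-methoxyphenyl]-3-iodo-4H-pyran-4-one, via lithium dienolate 9 (not isolated), via pentenedione 10 (not isolated)
Conditions: LiN(SiMe3)2 (2.1 equiv), THF, −78 °C; then 6, −78 °C; then CF3CO2H, CH2Cl2, rt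
Reagents that add atoms: none
Why: C-acylation of the kinetic methyl-ketone enolate with the aroyl chloride gives a 1,3-diketone whose enol oxygen closes onto the β-methoxy enone carbon with loss of methanol under acid (γ-pyranone synthesis by acylation and cyclocondensation), and the iodine is carried through unchanged.

Step 7
Reactants: 12 dimethyl squarate
Product: 13 1,2-dimethoxy-5,8-dioxaspiro[3.4]oct-1-en-3-one
Conditions: Me3SiOCH2CH2OSiMe3, Me3SiOTf (cat.), CH2Cl2, −78 °C → rt
Reagents that add atoms: 1,2-bis(trimethylsilyloxy)ethane C[Si](C)(C)OCCO[Si](C)(C)C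
Why: Silyl-triflate-catalysed ketalisation with the bis-silyl ether of ethylene glycol should stop at the mono-ketal, because the remaining carbonyl is then a plain vinylogous ester and no longer activated by a neighbouring carbonyl.

Step 8
Reactants: 13 1,2-dimethoxy-5,8-dioxaspiro[3.4]oct-1-en-3-one
Product: 14 1-(benzyloxy)-2-methoxy-5,8-dioxaspiro[3.4]oct-1-en-3-one
Conditions: BnOH (5 equiv), NaH (cat.), THF, 0 °C → rt, MeOH removed under reduced pressure
Reagents that add atoms: benzyl alcohol OCc1ccccc1
Why: Alkoxide-catalysed vinylogous transesterification (conjugate addition–elimination) can only occur at the β-carbon of the enone, so benzyloxy replaces the methoxy group next to the ketal carbon while the α-methoxy group and the ketal stay in place.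

Step 9
Reactants: 11 6-[2,5-bis(benzyloxy)-4-methoxyphenyl]-3-iodo-4H-pyran-4-one; 14 1-(benzyloxy)-2-methoxy-5,8-dioxaspiro[3.4]oct-1-en-3-one
Product: 16 racemic 6-[2,5-bis(benzyloxy)-4-methoxyphenyl]-3-[1-(benzyloxy)-3-hydroxy-2-methoxy-5,8-dioxaspiro[3.4]oct-1-en-3-yl]-4H-pyran-4-one, via pyranonylmagnesium chloride 15 (not isolated)
Conditions: iPrMgCl·LiCl, THF, −40 °C; then 14 (LaCl3·2LiCl optional), −40 → −20 °C; aq. NH4Cl
Reagents that add atoms: none
Why: Iodine–magnesium exchange on an α-iodo-β-alkoxy enone gives an alkenyl Grignard reagent that is stable at low temperature and adds 1,2 to the only carbonyl of 14, which lies next to the methoxy carbon; the new carbinol centre is formed racemic and is not needed later.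

Step 10
Reactants: 16 racemic 6-[2,5-bis(benzyloxy)-4-methoxyphenyl]-3-[1-(benzyloxy)-3-hydroxy-2-methoxy-5,8-dioxaspiro[3.4]oct-1-en-3-yl]-4H-pyran-4-one
Product: 17 racemic 2-(benzyloxy)-4-hydroxy-3-methoxy-4-{6-[2,5-bis(benzyloxy)-4-methoxyphenyl]-4-oxo-4H-pyran-3-yl}cyclobut-2-en-1-one
Conditions: 1 M aq. HCl, THF, 0 °C → rt
Reagents that add atoms: water O
Why: Mild acid hydrolysis of the ketal should outrun ionisation of the tertiary alcohol, because the ketal gives an oxocarbenium ion with two alkoxy donors, and once the carbonyl is free it disfavours any later loss of the hydroxyl.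

Step 11
Reactants: 17 racemic 2-(benzyloxy)-4-hydroxy-3-methoxy-4-{6-[2,5-bis(benzyloxy)-4-methoxyphenyl]-4-oxo-4H-pyran-3-yl}cyclobut-2-en-1-one
Product: 20 7-(benzyloxy)-2-[2,5-bis(benzyloxy)-4-methoxyphenyl]-5,8-dihydroxy-6-methoxy-4H-chromen-4-one, via dienylketene 18 (not isolated), via cyclohexadienone 19 (not isolated)
Conditions: degassed toluene (or p-xylene), 110 °C, Ar
Reagents that add atoms: none
Why: This is a Moore-type thermal ring expansion of a 4-alkenyl-4-hydroxycyclobutenone: conrotatory 4π opening of the C1–C4 bond, with the hydroxyl rotating outward, places the pyranonyl group cis to the ketene in dienylketene 18. The ketene carbon then closes on pyranone C2 in a thermal 6π electrocyclisation, with the pyranone C2=C3 bond as the third π component, which forms the C8–C8a bond and the six-membered ring A as the 8aH-dienone 19. Enolisation of the C8a–H of 19 aromatises ring A to the 5,8-hydroquinone; the transient C8a centre is lost, so no stereocentre has to be controlled. The selectivity needed is the outward rotation of the oxygen substituent, since an inward hydroxyl would add to the ketene; the donor character of the hydroxyl secures it, and pyranone C2 is the only carbon terminus within reach. The C6–OMe and C7–OBn positions are already fixed in 17, because the carbinol carbon (future C5) is bonded to the methoxy-bearing carbon.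

Step 12
Reactants: 20 7-(benzyloxy)-2-[2,5-bis(benzyloxy)-4-methoxyphenyl]-5,8-dihydroxy-6-methoxy-4H-chromen-4-one
Product: 21 7-(benzyloxy)-2-[2,5-bis(benzyloxy)-4-methoxyphenyl]-5-hydroxy-6,8-dimethoxy-4H-chromen-4-one
Conditions: MeI (1.2 equiv), K2CO3, acetone, rt, Ar
Reagents that add atoms: iodomethane CI
Why: Partial O-methylation of a 5,8-dihydroxyflavone should take the 8-OH, because the 5-OH is held in a hydrogen bond to the C4 carbonyl and is far less acidic and less nucleophilic.

Step 13
Reactants: 21 7-(benzyloxy)-2-[2,5-bis(benzyloxy)-4-methoxyphenyl]-5-hydroxy-6,8-dimethoxy-4H-chromen-4-one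
Product: 22 2-(2,5-dihydroxy-4-methoxyphenyl)-5,7-dihydroxy-6,8-dimethoxy-4H-chromen-4-one (CNP0297724.0)
Conditions: H2 (1 atm), Pd/C (10% palladium on carbon), EtOAc/MeOH, rt; stopped after uptake of three equivalents; work-up under Ar
Reagents that add atoms: none
Why: Catalytic hydrogenolysis cleaves the three aryl benzyl ethers, and the flavone C2=C3 bond and the methyl ethers should survive at ambient pressure and temperature.

**Compound list**

1 | methoxyhydroquinone (2-methoxybenzene-1,4-diol) | COc1cc(O)ccc1O | starting material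
2 | 1,4-bis(benzyloxy)-2-methoxybenzene | COc1cc(OCc2ccccc2)ccc1OCc1ccccc1 | intermediate
3 | N-[2,5-bis(benzyloxy)-4-methoxybenzylidene]-N-methylmethanaminium chloride | COc1cc(OCc2ccccc2)c(C=[N+](C)C)cc1OCc1ccccc1.[Cl-] | intermediate
4 | 2,5-bis(benzyloxy)-4-methoxybenzaldehyde | COc1cc(OCc2ccccc2)c(C=O)cc1OCc1ccccc1 | intermediate
5 | 2,5-bis(benzyloxy)-4-methoxybenzoic acid | COc1cc(OCc2ccccc2)c(C(=O)O)cc1OCc1ccccc1 | intermediate
6 | 2,5-bis(benzyloxy)-4-methoxybenzoyl chloride | COc1cc(OCc2ccccc2)c(C(=O)Cl)cc1OCc1ccccc1 | intermediate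
7 | (E)-4-methoxybut-3-en-2-one | CO/C=C/C(C)=O | starting material
8 | (Z)-3-iodo-4-methoxybut-3-en-2-one | CO/C=C(\I)C(C)=O | intermediate
9 | lithium (3Z)-3-iodo-4-methoxybuta-1,3-dien-2-olate | CO/C=C(\I)C(=C)O[Li] | intermediate
10 | (4Z)-1-[2,5-bis(benzyloxy)-4-methoxyphenyl]-4-iodo-5-methoxypent-4-ene-1,3-dione | CO/C=C(\I)C(=O)CC(=O)c1cc(OCc2ccccc2)c(OC)cc1OCc1ccccc1 | intermediate
11 | 6-[2,5-bis(benzyloxy)-4-methoxyphenyl]-3-iodo-4H-pyran-4-one | O=c1cc(-c2cc(OCc3ccccc3)c(OC)cc2OCc2ccccc2)occ1I | intermediate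
12 | dimethyl squarate (3,4-dimethoxycyclobut-3-ene-1,2-dione) | COC1=C(OC)C(=O)C1=O | starting material
13 | 1,2-dimethoxy-5,8-dioxaspiro[3.4]oct-1-en-3-one | COC1=C(OC)C2(OCCO2)C1=O | intermediate
14 | 1-(benzyloxy)-2-methoxy-5,8-dioxaspiro[3.4]oct-1-en-3-one | COC1=C(OCc2ccccc2)C2(OCCO2)C1=O | intermediate
15 | {6-[2,5-bis(benzyloxy)-4-methoxyphenyl]-4-oxo-4H-pyran-3-yl}magnesium chloride (LiCl complex) | O=c1cc(-c2cc(OCc3ccccc3)c(OC)cc2OCc2ccccc2)occ1[Mg]Cl | intermediate
16 | racemic 6-[2,5-bis(benzyloxy)-4-methoxyphenyl]-3-[1-(benzyloxy)-3-hydroxy-2-methoxy-5,8-dioxaspiro[3.4]oct-1-en-3-yl]-4H-pyran-4-one | COC1=C(OCc2ccccc2)C2(OCCO2)C1(O)c1coc(-c2cc(OCc3ccccc3)c(OC)cc2OCc2ccccc2)cc1=O | intermediate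
17 | racemic 2-(benzyloxy)-4-hydroxy-3-methoxy-4-{6-[2,5-bis(benzyloxy)-4-methoxyphenyl]-4-oxo-4H-pyran-3-yl}cyclobut-2-en-1-one | COC1=C(OCc2ccccc2)C(=O)C1(O)c1coc(-c2cc(OCc3ccccc3)c(OC)cc2OCc2ccccc2)cc1=O | intermediate
18 | (3Z)-2-(benzyloxy)-4-hydroxy-3-methoxy-4-{6-[2,5-bis(benzyloxy)-4-methoxyphenyl]-4-oxo-4H-pyran-3-yl}buta-1,3-dien-1-one (dienylketene) | O=C=C(OCc1ccccc1)/C(OC)=C(/O)c1coc(-c2cc(OCc3ccccc3)c(OC)cc2OCc2ccccc2)cc1=O | intermediate
19 | racemic 7-(benzyloxy)-2-[2,5-bis(benzyloxy)-4-methoxyphenyl]-5-hydroxy-6-methoxy-8aH-chromene-4,8-dione | O=C1C(OCc2ccccc2)=C(OC)C(O)=C2C(=O)C=C(c3cc(OCc4ccccc4)c(OC)cc3OCc3ccccc3)OC12 | intermediate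
20 | 7-(benzyloxy)-2-[2,5-bis(benzyloxy)-4-methoxyphenyl]-5,8-dihydroxy-6-methoxy-4H-chromen-4-one | COc1cc(OCc2ccccc2)c(-c2cc(=O)c3c(O)c(OC)c(OCc4ccccc4)c(O)c3o2)cc1OCc1ccccc1 | intermediate
21 | 7-(benzyloxy)-2-[2,5-bis(benzyloxy)-4-methoxyphenyl]-5-hydroxy-6,8-dimethoxy-4H-chromen-4-one | COc1cc(OCc2ccccc2)c(-c2cc(=O)c3c(O)c(OC)c(OCc4ccccc4)c(OC)c3o2)cc1OCc1ccccc1 | intermediate
22 | 2-(2,5-dihydroxy-4-methoxyphenyl)-5,7-dihydroxy-6,8-dimethoxy-4H-chromen-4-one | COc1cc(O)c(-c2cc(=O)c3c(O)c(OC)c(O)c(OC)c3o2)cc1O | target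

**Step count**

Total: 13 steps. Longest linear sequence: 10 steps (steps 1, 2, 3, 4, 6, 9, 10, 11, 12, 13).

**Steps most likely to fail**

1. Step 11. If the 6π closure onto the electron-poor pyranone C2=C3 bond is slow, or the hydroxyl rotates inward, the hydroxyl would add to the ketene and give a butenolide; the free hydroquinone may also be oxidised by air during isolation. The fallback sets out from 17 and masks the hydroxyl before heating. Silylation (Me3SiCl, imidazole, DMF) should give the trimethylsilyl ether of 17, 2-(benzyloxy)-3-methoxy-4-(trimethylsilyloxy)-4-{6-[2,5-bis(benzyloxy)-4-methoxyphenyl]-4-oxo-4H-pyran-3-yl}cyclobut-2-en-1-one F1. Thermolysis of F1 in toluene leaves the ketene no hydroxyl to capture it, and an unproductive ketene isomer can only return to the cyclobutenone, so the electrocyclisation should give 7-(benzyloxy)-2-[2,5-bis(benzyloxy)-4-methoxyphenyl]-8-hydroxy-6-methoxy-5-(trimethylsilyloxy)-4H-chromen-4-one F2. Methanolysis of the silyl ether (citric acid, MeOH) rejoins the route at 20.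

2. Step 9. Addition to the deactivated vinylogous-ester carbonyl of 14 may be slower than fragmentation of the magnesiated pyranone (β-elimination of the ring oxygen) or than conjugate addition with loss of benzyloxide. The fallback sets out from 11 and 12, replaces the ketal by a far more electrophilic squarate diester, and moves the alkoxy differentiation to after the addition. Compound 12 is transesterified with benzyl alcohol (cat. CF3CO2H, toluene, reflux) to dibenzyl squarate F3. The Grignard reagent 15, made from 11 as before, is added to F3 at −78 °C to give racemic 2,3-bis(benzyloxy)-4-hydroxy-4-{6-[2,5-bis(benzyloxy)-4-methoxyphenyl]-4-oxo-4H-pyran-3-yl}cyclobut-2-en-1-one F4. In F4 only the benzyloxy group at C3 (next to the carbinol) is a vinylogous ester, and it is exchanged with methanol (cat. NaOMe, MeOH, 0 °C). The fallback rejoins the route at 17 and bypasses 16 and step 10.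

3. Step 6. The iodinated dienolate may be acylated on oxygen, or may decompose before C-acylation, so the diketone needed for ring closure is not formed. The fallback sets out from aldehyde 4 and builds ring C by a cycloaddition. A BF3·OEt2-promoted hetero-Diels–Alder reaction of 4 with (E)-1-methoxy-3-(trimethylsilyloxy)buta-1,3-diene (CH2Cl2, −78 °C; then CF3CO2H) should give racemic 2-[2,5-bis(benzyloxy)-4-methoxyphenyl]-2,3-dihydro-4H-pyran-4-one F5. α-Iodination (I2, pyridine, CH2Cl2) can only occur at the single vinylic α-carbon, giving racemic 2-[2,5-bis(benzyloxy)-4-methoxyphenyl]-5-iodo-2,3-dihydro-4H-pyran-4-one F6. Dehydrogenation of the C2–C3 bond (DDQ, dioxane, heat) rejoins the route at 11.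

**Further compounds**

F1 | step 11 | racemic 2-(benzyloxy)-3-methoxy-4-(trimethylsilyloxy)-4-{6-[2,5-bis(benzyloxy)-4-methoxyphenyl]-4-oxo-4H-pyran-3-yl}cyclobut-2-en-1-one | COC1=C(OCc2ccccc2)C(=O)C1(O[Si](C)(C)C)c1coc(-c2cc(OCc3ccccc3)c(OC)cc2OCc2ccccc2)cc1=O
F2 | step 11 | 7-(benzyloxy)-2-[2,5-bis(benzyloxy)-4-methoxyphenyl]-8-hydroxy-6-methoxy-5-(trimethylsilyloxy)-4H-chromen-4-one | COc1cc(OCc2ccccc2)c(-c2cc(=O)c3c(O[Si](C)(C)C)c(OC)c(OCc4ccccc4)c(O)c3o2)cc1OCc1ccccc1
F3 | step 9 | dibenzyl squarate (3,4-bis(benzyloxy)cyclobut-3-ene-1,2-dione) | O=C1C(=O)C(OCc2ccccc2)=C1OCc1ccccc1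
F4 | step 9 | racemic 2,3-bis(benzyloxy)-4-hydroxy-4-{6-[2,5-bis(benzyloxy)-4-methoxyphenyl]-4-oxo-4H-pyran-3-yl}cyclobut-2-en-1-one | O=C1C(OCc2ccccc2)=C(OCc2ccccc2)C1(O)c1coc(-c2cc(OCc3ccccc3)c(OC)cc2OCc2ccccc2)cc1=O
F5 | step 6 | racemic 2-[2,5-bis(benzyloxy)-4-methoxyphenyl]-2,3-dihydro-4H-pyran-4-one | O=C1C=COC(c2cc(OCc3ccccc3)c(OC)cc2OCc2ccccc2)C1
F6 | step 6 | racemic 2-[2,5-bis(benzyloxy)-4-methoxyphenyl]-5-iodo-2,3-dihydro-4H-pyran-4-one | O=C1CC(c2cc(OCc3ccccc3)c(OC)cc2OCc2ccccc2)OC=C1I
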